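**Strategy.** The target is epicatechin-(4β→6)-epicatechin-(4β→8)-epicatechin-(4β→6)-epicatechin (units A to D, top to bottom). Units B, C and D are taken from (−)-epicatechin; the pyran ring C of unit A is built. The plan rests on reading O1–C2–C3–C4 of unit A as a 1,3-diketone hung on a 2-fluoroaryl ketone: with C4 as a carbonyl, C3–H is acidic and the C8a–F bond of ring A is open to substitution. One operation, C-acylation then intramolecular SNAr, joins C2–C3 and O1–C8a from a trifluorophenyl ketone and an aroyl chloride to give an achiral flavonol ether. Asymmetric hydrogenation then sets C2 and C3 cis, and the C4 oxygen serves as leaving group for the interflavan bond.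

Key step: step 2

Remark: flavan numbering (O1, C2, C3, C4, C4a, C5–C8, C8a) is used for every unit, and α/β refer to the usual flavan drawing, in which the 2-aryl and 3-oxygen of an epicatechin unit are both α. Compounds 1, 2, 5 and 12 are taken as catalogue compounds.

**Step 1**
Reactants: 1 1,3,5-trifluorobenzene; 2 2-(benzyloxy)-N-methoxy-N-methylacetamide
Product: 4 2-(benzyloxy)-1-(2,4,6-trifluorophenyl)ethan-1-one, via 2,4,6-trifluorophenyllithium 3 (not isolated)
Conditions: n-BuLi (1.05 equiv), THF, −78 °C, 1 h; then 2, −78 → −40 °C; work-up with water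
Reagents that add atoms: none
Why: Deprotonation between two fluorines (ortho-lithiation) gives the aryllithium, which is kept cold to avoid aryne formation and is acylated once by the Weinreb amide (Weinreb ketone synthesis).

**Step 2**
Reactants: 4 2-(benzyloxy)-1-(2,4,6-trifluorophenyl)ethan-1-one; 5 3,4-bis(benzyloxy)benzoyl chloride
Product: 7 3-(benzyloxy)-2-[3,4-bis(benzyloxy)phenyl]-5,7-difluoro-4H-chromen-4-one, via 1,3-diketone 6 (not isolated)
Conditions: LiN(SiMe3)2 (2.2 equiv), THF, −78 °C; then 5, −78 → 0 °C; then DMF, 80 °C (one pot)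
Reagents that add atoms: none
Why: The lithium enolate of 4 (C3) is C-acylated by 5 in a Claisen-type condensation that forms C2–C3, and the second equivalent of base drains the product as the chelated enolate of 1,3-diketone 6, whose enolate oxygen on C2 (the future O1) then attacks C8a of ring A, ipso to an ortho fluorine, in an intramolecular addition–elimination (SNAr) that forms O1–C8a and expels fluoride. The closest known reaction type is the one-pot acylation/SNAr cyclization of 2-fluoroaryl ketones to chromones and flavones (Baker–Venkataraman-type diketone formation followed by O-arylation). Ring C closes as a six-membered ring by O-attack on the aromatic carbon through a Meisenheimer intermediate whose charge rests on C4a and is taken up by the C4 carbonyl and the two remaining fluorines. No stereocenter is formed here; C2 and C3 leave the step as a tetrasubstituted C2=C3 enol-ether double bond and are set together in step 4. The step needs C- over O-acylation, which the lithium enolate in THF at low temperature and the irreversible deprotonation of 6 should secure, and O- over C-arylation, which is secured because only O1 can reach C8a in a six-membered transition state; the two ortho fluorines are equivalent, so no regiochemical question arises.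

**Step 3**
Reactants: 7 3-(benzyloxy)-2-[3,4-bis(benzyloxy)phenyl]-5,7-difluoro-4H-chromen-4-one
Product: 9 3,5,7-tris(benzyloxy)-2-[3,4-bis(benzyloxy)phenyl]-4H-chromen-4-one (penta-O-benzylquercetin), via 5-fluoro-7-benzyloxy flavone 8 (not isolated)
Conditions: BnOH (2.5 equiv), NaH (2.5 equiv), DMF, 0 → 80 °C
Reagents that add atoms: benzyl alcohol, OCc1ccccc1
Why: Two SNAr displacements of fluoride by benzyloxide, first at C7 (para to the C4 carbonyl) and then at C5 (ortho), both activated by the pyranone carbonyl, while the 3-alkoxy-substituted C2 is a poor Michael acceptor so ring opening should not compete.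

**Step 4**
Reactants: 9 3,5,7-tris(benzyloxy)-2-[3,4-bis(benzyloxy)phenyl]-4H-chromen-4-one
Product: 11 (2R,3R,4R)-3,5,7-tris(benzyloxy)-2-[3,4-bis(benzyloxy)phenyl]chroman-4-ol (all-cis: 2-aryl, 3-OBn and 4-OH on the α face), via cis-flavanonol 10 (not isolated)
Conditions: H2 (150 bar), [Ru(cod)(2-methylallyl)2] (5 mol %), 1,3-bis[(R)-1-(1-naphthyl)ethyl]-4,5-dihydroimidazolium tetrafluoroborate (10 mol %), KOtBu (12 mol %), toluene, 40 °C
Reagents that add atoms: none
Why: Proposed new method: a ruthenium hydride carrying the chiral N-heterocyclic carbene should add H2 in a syn fashion to one enantioface of the tetrasubstituted, vinylogous-ester C2=C3 bond, so that the 2-aryl and 3-benzyloxy groups necessarily end up cis (relative control by syn addition, absolute control by the carbene, whose antipode is picked to give 2R), and should then reduce the C4 ketone of 10 from the same open face before C3 can epimerize, giving the all-cis alcohol whose C4 configuration is of no consequence because C4 is ionized in step 9; the closest known reaction type is the Ru–NHC-catalysed asymmetric hydrogenation of flavones and chromones to flavanones and cis-flavanols, which has not been shown for 3-alkoxy-substituted (tetrasubstituted) flavone double bonds.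

**Step 5**
Reactants: 12 (−)-epicatechin
Product: 13 5,7,3',4'-tetra-O-benzyl-(−)-epicatechin
Conditions: BnBr (4.4 equiv), K2CO3 (5 equiv), DMF, 0 °C → rt
Reagents that add atoms: benzyl bromide, BrCc1ccccc1
Why: Williamson ether synthesis in which carbonate deprotonates only the four phenols, so the secondary 3-OH stays free and no stereocenter is touched.

**Step 6**
Reactants: 13 5,7,3',4'-tetra-O-benzyl-(−)-epicatechin
Product: 14 8-bromo-5,7,3',4'-tetra-O-benzyl-(−)-epicatechin
Conditions: NBS (1.0 equiv), CH2Cl2, −78 °C → rt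
Reagents that add atoms: N-bromosuccinimide, O=C1CCC(=O)N1Br
Why: Electrophilic aromatic bromination should go to C8 of ring A, the more accessible of the two activated positions (C6 lies between two benzyloxy groups), as is usual for 5,7-di-O-alkyl flavan-3-ols.

**Step 7**
Reactants: 13 5,7,3',4'-tetra-O-benzyl-(−)-epicatechin
Product: 15 4β-(2-ethoxyethoxy)-5,7,3',4'-tetra-O-benzyl-(−)-epicatechin (4-alkoxy trans to the 3-OH)
Conditions: DDQ (2 equiv), 2-ethoxyethanol (5 equiv), CH2Cl2, rt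
Reagents that add atoms: 2-ethoxyethanol, CCOCCO
Why: Benzylic oxidation by hydride transfer from C4 to DDQ gives the ring-A-stabilized C4 cation, which the alcohol captures on the β face, trans to the 3-OH.

**Step 8**
Reactants: 15 4β-(2-ethoxyethoxy)-5,7,3',4'-tetra-O-benzyl-(−)-epicatechin; 14 8-bromo-5,7,3',4'-tetra-O-benzyl-(−)-epicatechin
Product: 16 dimer C–D, [5,7,3',4'-tetra-O-benzylepicatechin]-(4β→6)-[8-bromo-5,7,3',4'-tetra-O-benzylepicatechin]
Conditions: Me3SiOTf (0.2 equiv), 14 (3 equiv), CH2Cl2, −78 °C, slow addition of 15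
Reagents that add atoms: none
Why: Lewis-acid ionization of the 4-alkoxy group gives the C4 cation, which undergoes Friedel–Crafts interflavan coupling at C6 of 14 (its only free ring-A position, C8 being blocked by bromine) from the β face, anti to the α-disposed 3-OH and 2-aryl groups, so the new stereocenter is 4β.

**Step 9**
Reactants: 11 (2R,3R,4R)-3,5,7-tris(benzyloxy)-2-[3,4-bis(benzyloxy)phenyl]chroman-4-ol; 14 8-bromo-5,7,3',4'-tetra-O-benzyl-(−)-epicatechin
Product: 17 dimer A–B, [3,5,7,3',4'-penta-O-benzylepicatechin]-(4β→6)-[8-bromo-5,7,3',4'-tetra-O-benzylepicatechin]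
Conditions: Me3SiOTf (0.2 equiv), 14 (3 equiv), CH2Cl2, −78 → −40 °C, slow addition of 11
Reagents that add atoms: none
Why: Ionization of the benzylic 4-hydroxyl gives the C4 cation of unit A, which is attacked by C6 of 14 (C8 blocked by bromine) from the β face, anti to the 3-benzyloxy and 2-aryl groups, setting C4 as 4β (3,4-trans) in a Friedel–Crafts interflavan coupling; excess 14 and slow addition hold back self-condensation.

**Step 10**
Reactants: 17 dimer A–B
Product: 18 dimer A–B carrying a 4β-(2-ethoxyethoxy) group on unit B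
Conditions: DDQ (1.5 equiv), 2-ethoxyethanol (5 equiv), CH2Cl2, 0 °C → rt
Reagents that add atoms: 2-ethoxyethanol, CCOCCO
Why: DDQ benzylic oxidation should take hydride from the only benzylic methylene, C4 of unit B, since the methine C4–H of unit A is tertiary and shielded by two ortho-disubstituted rings, and the alcohol traps the cation trans to the 3-OH.

**Step 11**
Reactants: 18 dimer A–B carrying a 4β-(2-ethoxyethoxy) group on unit B; 16 dimer C–D
Product: 19 protected tetramer, heptadeca-O-benzyl-8,8-dibromo (units B and D) derivative of the target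
Conditions: Me3SiOTf (0.2 equiv), 16 (3 equiv), CH2Cl2, −78 → −40 °C, slow addition of 18
Reagents that add atoms: none
Why: Ionization of the 4-alkoxy group of unit B gives its C4 cation, which is attacked by C8 of unit C of 16 (the more nucleophilic and less hindered of its two free ring-A positions) from the β face, setting the central 4β→8 bond by Friedel–Crafts interflavan coupling.

**Step 12**
Reactants: 19 protected tetramer
Product: 20 epicatechin-(4β→6)-epicatechin-(4β→8)-epicatechin-(4β→6)-epicatechin (target)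
Conditions: H2 (1 atm), Pd(OH)2/C, Et3N (4 equiv), THF/MeOH/H2O, rt
Reagents that add atoms: none
Why: Catalytic hydrogenolysis cleaves all seventeen benzyl ethers and both aryl C–Br bonds, while triethylamine takes up HBr so the acid-labile interflavan bonds and the stereocenters stay intact.

**Compound list**

1 | 1,3,5-trifluorobenzene | Fc1cc(F)cc(F)c1 | starting material
2 | 2-(benzyloxy)-N-methoxy-N-methylacetamide | CON(C)C(=O)COCc1ccccc1 | starting material
3 | 2,4,6-trifluorophenyllithium | [Li]c1c(F)cc(F)cc1F | intermediate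
4 | 2-(benzyloxy)-1-(2,4,6-trifluorophenyl)ethan-1-one | O=C(COCc1ccccc1)c1c(F)cc(F)cc1F | intermediate
5 | 3,4-bis(benzyloxy)benzoyl chloride | O=C(Cl)c1ccc(OCc2ccccc2)c(OCc2ccccc2)c1 | starting material
6 | 2-(benzyloxy)-1-[3,4-bis(benzyloxy)phenyl]-3-(2,4,6-trifluorophenyl)propane-1,3-dione (present as its lithium enolate) | O=C(c1ccc(OCc2ccccc2)c(OCc2ccccc2)c1)C(OCc1ccccc1)C(=O)c1c(F)cc(F)cc1F | intermediate
7 | 3-(benzyloxy)-2-[3,4-bis(benzyloxy)phenyl]-5,7-difluoro-4H-chromen-4-one | O=c1c(OCc2ccccc2)c(-c2ccc(OCc3ccccc3)c(OCc3ccccc3)c2)oc2cc(F)cc(F)c12 | intermediate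
8 | 3,7-bis(benzyloxy)-2-[3,4-bis(benzyloxy)phenyl]-5-fluoro-4H-chromen-4-one | O=c1c(OCc2ccccc2)c(-c2ccc(OCc3ccccc3)c(OCc3ccccc3)c2)oc2cc(OCc3ccccc3)cc(F)c12 | intermediate
9 | 3,5,7-tris(benzyloxy)-2-[3,4-bis(benzyloxy)phenyl]-4H-chromen-4-one | O=c1c(OCc2ccccc2)c(-c2ccc(OCc3ccccc3)c(OCc3ccccc3)c2)oc2cc(OCc3ccccc3)cc(OCc3ccccc3)c12 | intermediate
10 | (2R,3S)-3,5,7-tris(benzyloxy)-2-[3,4-bis(benzyloxy)phenyl]chroman-4-one (2,3-cis) | c1ccccc1COc1cc(OCc2ccccc2)c2c(c1)O[C@H](c1ccc(OCc3ccccc3)c(OCc3ccccc3)c1)[C@H](OCc1ccccc1)C2=O | intermediate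
11 | (2R,3R,4R)-3,5,7-tris(benzyloxy)-2-[3,4-bis(benzyloxy)phenyl]chroman-4-ol (all-cis) | c1ccccc1COc1cc(OCc2ccccc2)c2c(c1)O[C@H](c1ccc(OCc3ccccc3)c(OCc3ccccc3)c1)[C@H](OCc1ccccc1)[C@@H]2O | intermediate
12 | (−)-epicatechin, (2R,3R)-2-(3,4-dihydroxyphenyl)chromane-3,5,7-triol | Oc1cc(O)c2c(c1)O[C@H](c1ccc(O)c(O)c1)[C@H](O)C2 | starting material
13 | 5,7,3',4'-tetra-O-benzyl-(−)-epicatechin | c1ccccc1COc1cc(OCc2ccccc2)c2c(c1)O[C@H](c1ccc(OCc3ccccc3)c(OCc3ccccc3)c1)[C@H](O)C2 | intermediate
14 | 8-bromo-5,7,3',4'-tetra-O-benzyl-(−)-epicatechin | c1ccccc1COc1cc(OCc2ccccc2)c2c(c1Br)O[C@H](c1ccc(OCc3ccccc3)c(OCc3ccccc3)c1)[C@H](O)C2 | intermediate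
15 | 4β-(2-ethoxyethoxy)-5,7,3',4'-tetra-O-benzyl-(−)-epicatechin | c1ccccc1COc1cc(OCc2ccccc2)c2c(c1)O[C@H](c1ccc(OCc3ccccc3)c(OCc3ccccc3)c1)[C@H](O)[C@H]2OCCOCC | intermediate
16 | dimer C–D: [5,7,3',4'-tetra-O-benzylepicatechin]-(4β→6)-[8-bromo-5,7,3',4'-tetra-O-benzylepicatechin] | c1ccccc1COc1cc(OCc2ccccc2)c2c(c1)O[C@H](c1ccc(OCc3ccccc3)c(OCc3ccccc3)c1)[C@H](O)[C@H]2c1c(OCc2ccccc2)c(Br)c2c(c1OCc1ccccc1)C[C@@H](O)[C@@H](c1ccc(OCc3ccccc3)c(OCc3ccccc3)c1)O2 | intermediate
17 | dimer A–B: [3,5,7,3',4'-penta-O-benzylepicatechin]-(4β→6)-[8-bromo-5,7,3',4'-tetra-O-benzylepicatechin] | c1ccccc1COc1cc(OCc2ccccc2)c2c(c1)O[C@H](c1ccc(OCc3ccccc3)c(OCc3ccccc3)c1)[C@H](OCc1ccccc1)[C@H]2c1c(OCc2ccccc2)c(Br)c2c(c1OCc1ccccc1)C[C@@H](O)[C@@H](c1ccc(OCc3ccccc3)c(OCc3ccccc3)c1)O2 | intermediate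
18 | dimer A–B with 4β-(2-ethoxyethoxy) on unit B | c1ccccc1COc1cc(OCc2ccccc2)c2c(c1)O[C@H](c1ccc(OCc3ccccc3)c(OCc3ccccc3)c1)[C@H](OCc1ccccc1)[C@H]2c1c(OCc2ccccc2)c(Br)c2c(c1OCc1ccccc1)[C@H](OCCOCC)[C@@H](O)[C@@H](c1ccc(OCc3ccccc3)c(OCc3ccccc3)c1)O2 | intermediate
19 | protected tetramer: A (penta-O-benzyl)-(4β→6)-B (tetra-O-benzyl, 8-bromo)-(4β→8)-C (tetra-O-benzyl)-(4β→6)-D (tetra-O-benzyl, 8-bromo) | c1ccccc1COc1cc(OCc2ccccc2)c2c(c1)O[C@H](c1ccc(OCc3ccccc3)c(OCc3ccccc3)c1)[C@H](OCc1ccccc1)[C@H]2c1c(OCc2ccccc2)c(Br)c2c(c1OCc1ccccc1)[C@H](c1c(OCc4ccccc4)cc(OCc4ccccc4)c3c1O[C@H](c1ccc(OCc4ccccc4)c(OCc4ccccc4)c1)[C@H](O)[C@H]3c1c(OCc4ccccc4)c(Br)c3c(c1OCc1ccccc1)C[C@@H](O)[C@@H](c1ccc(OCc4ccccc4)c(OCc4ccccc4)c1)O3)[C@@H](O)[C@@H](c1ccc(OCc3ccccc3)c(OCc3ccccc3)c1)O2 | intermediate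
20 | epicatechin-(4β→6)-epicatechin-(4β→8)-epicatechin-(4β→6)-epicatechin | Oc1cc(O)c2c(c1)O[C@H](c1ccc(O)c(O)c1)[C@H](O)[C@H]2c1c(O)cc2c(c1O)[C@H](c1c(O)cc(O)c3c1O[C@H](c1ccc(O)c(O)c1)[C@H](O)[C@H]3c1c(O)cc3c(c1O)C[C@@H](O)[C@@H](c1ccc(O)c(O)c1)O3)[C@@H](O)[C@@H](c1ccc(O)c(O)c1)O2 | target

**Count.** Total steps: 12. Longest linear sequence: 8 steps (1, 2, 3, 4, 9, 10, 11, 12).

**Steps most likely to fail**

Step 4 (Proposed new method). The hindered tetrasubstituted C2=C3 bond may not turn over, the enantiofacial discrimination may be poor, or ketone 10 may epimerize at C3 before it is reduced. The fallback uses known chemistry, sets out from 9 and comes back at 17. Compound 9 is reduced with LiAlH4 (THF, 60 °C) to the achiral enol ether 3,5,7-tris(benzyloxy)-2-[3,4-bis(benzyloxy)phenyl]-4H-chromene F1. Its C2=C3 bond is hydrogenated with H2 and [Ir(cod)(PCy3)(py)]PF6 in CH2Cl2, which leaves benzyl ethers alone and by syn addition can only give racemic 2,3-cis-3,5,7,3',4'-penta-O-benzylepicatechin F2. The enantiomers are separated on a chiral stationary phase to give (2R,3R)-3,5,7,3',4'-penta-O-benzylepicatechin F3. DDQ and 2-ethoxyethanol, as in step 7, then give 4β-(2-ethoxyethoxy)-3,5,7,3',4'-penta-O-benzylepicatechin F4, which is coupled with 14 under the conditions of step 8 to reach 17.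

Step 10. Hydride abstraction may occur at the doubly benzylic C4–H of unit A instead of C4 of unit B, or the dimer may be over-oxidized. The fallback avoids oxidizing a dimer by orthogonal activation; it sets out from 14 and comes back at 19. Compound 14 is oxidized with DDQ and 2-ethoxyethanol to 8-bromo-4β-(2-ethoxyethoxy)-5,7,3',4'-tetra-O-benzylepicatechin F5. Exchange with benzyl mercaptan and BF3·OEt2 (CH2Cl2, −78 °C) gives 8-bromo-4β-(benzylthio)-5,7,3',4'-tetra-O-benzylepicatechin F6. Compound 11 is coupled with F6 using BF3·OEt2, which ionizes the 4-hydroxyl of 11 but leaves the C–S bond alone, to give the A–B dimer with a 4β-benzylthio group on unit B F7. F7 is then activated with the thiophilic salt AgBF4 in the presence of 16 (THF, 0 °C) to reach 19.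

Step 11. The C4 cation of 18 may be intercepted by ring A of unit A of another molecule of 18 (self-condensation), or may attack C6 instead of C8 of unit C in the bulky dimer 16. The fallback builds the lower half one unit at a time; it sets out from 15 and comes back at 19. Compound 15 is converted with benzyl mercaptan and BF3·OEt2 into 4β-(benzylthio)-5,7,3',4'-tetra-O-benzylepicatechin F8. Compound 18 is coupled with a large excess of this small, C8-selective nucleophile (BF3·OEt2, CH2Cl2, −78 °C) to give the A–B–C trimer with a 4β-benzylthio group on unit C F9. F9 is activated with AgBF4 in the presence of 14, whose only free position is C6, to form the last 4β→6 bond and reach 19.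

**Further compounds**

F1 | step 4 | 3,5,7-tris(benzyloxy)-2-[3,4-bis(benzyloxy)phenyl]-4H-chromene | c1ccccc1COc1cc(OCc2ccccc2)c2c(c1)OC(c1ccc(OCc3ccccc3)c(OCc3ccccc3)c1)=C(OCc1ccccc1)C2
F2 | step 4 | racemic 2,3-cis-3,5,7,3',4'-penta-O-benzylepicatechin (both enantiomers) | c1ccccc1COc1cc(OCc2ccccc2)c2c(c1)O[C@H](c1ccc(OCc3ccccc3)c(OCc3ccccc3)c1)[C@H](OCc1ccccc1)C2.c1ccccc1COc1cc(OCc2ccccc2)c2c(c1)O[C@@H](c1ccc(OCc3ccccc3)c(OCc3ccccc3)c1)[C@@H](OCc1ccccc1)C2
F3 | step 4 | (2R,3R)-3,5,7,3',4'-penta-O-benzylepicatechin | c1ccccc1COc1cc(OCc2ccccc2)c2c(c1)O[C@H](c1ccc(OCc3ccccc3)c(OCc3ccccc3)c1)[C@H](OCc1ccccc1)C2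
F4 | step 4 | 4β-(2-ethoxyethoxy)-3,5,7,3',4'-penta-O-benzylepicatechin | c1ccccc1COc1cc(OCc2ccccc2)c2c(c1)O[C@H](c1ccc(OCc3ccccc3)c(OCc3ccccc3)c1)[C@H](OCc1ccccc1)[C@H]2OCCOCC
F5 | step 10 | 8-bromo-4β-(2-ethoxyethoxy)-5,7,3',4'-tetra-O-benzylepicatechin | c1ccccc1COc1cc(OCc2ccccc2)c2c(c1Br)O[C@H](c1ccc(OCc3ccccc3)c(OCc3ccccc3)c1)[C@H](O)[C@H]2OCCOCC
F6 | step 10 | 8-bromo-4β-(benzylthio)-5,7,3',4'-tetra-O-benzylepicatechin | c1ccccc1COc1cc(OCc2ccccc2)c2c(c1Br)O[C@H](c1ccc(OCc3ccccc3)c(OCc3ccccc3)c1)[C@H](O)[C@H]2SCc1ccccc1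
F7 | step 10 | dimer A–B with 4β-(benzylthio) on unit B | c1ccccc1COc1cc(OCc2ccccc2)c2c(c1)O[C@H](c1ccc(OCc3ccccc3)c(OCc3ccccc3)c1)[C@H](OCc1ccccc1)[C@H]2c1c(OCc2ccccc2)c(Br)c2c(c1OCc1ccccc1)[C@H](SCc1ccccc1)[C@@H](O)[C@@H](c1ccc(OCc3ccccc3)c(OCc3ccccc3)c1)O2
F8 | step 11 | 4β-(benzylthio)-5,7,3',4'-tetra-O-benzylepicatechin | c1ccccc1COc1cc(OCc2ccccc2)c2c(c1)O[C@H](c1ccc(OCc3ccccc3)c(OCc3ccccc3)c1)[C@H](O)[C@H]2SCc1ccccc1
F9 | step 11 | trimer A-(4β→6)-B(8-bromo)-(4β→8)-C with 4β-(benzylthio) on unit C | c1ccccc1COc1cc(OCc2ccccc2)c2c(c1)O[C@H](c1ccc(OCc3ccccc3)c(OCc3ccccc3)c1)[C@H](OCc1ccccc1)[C@H]2c1c(OCc2ccccc2)c(Br)c2c(c1OCc1ccccc1)[C@H](c1c(OCc4ccccc4)cc(OCc4ccccc4)c3c1O[C@H](c1ccc(OCc4ccccc4)c(OCc4ccccc4)c1)[C@H](O)[C@H]3SCc1ccccc1)[C@@H](O)[C@@H](c1ccc(OCc3ccccc3)c(OCc3ccccc3)c1)O2
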